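Take over this flask as I left it: stirred, gas phase held, nothing added.

    target + catalyst ⇌ isomer of the product + catalyst, rate k1*[catalyst]*[target] forward; the back reaction follows from the equilibrium constant (K1 = 1.55, k1 = 13.5 L mol⁻¹ h⁻¹)
    gas phase ⇌ dissolved gas, rate k2*(csat - [dissolved gas]) (k2 = 0.267 h⁻¹, csat = 20 mM)
    substrate + dissolved gas + catalyst → catalyst + target (k3 = 402 L² mol⁻² h⁻¹)
    dissolved gas ⇌ dormant form (K4 = 7.11, k4 = 0.0448 h⁻¹)

substrate 0.30 M; gas phase 20 mM (held); catalyst 3.0 mM; time 5.0 d

- amount of target at 5.0 d, in percent of the substrate charged
- concentration of dissolved gas in solution at 5.0 d, in percent of saturation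

The catalyst comes back unchanged, so I balanced the gas, whose ceiling of 20 mM is lower than the 0.30 M of substrate. Dissolved gas behaves like a tank filling towards saturation with coefficient T = 0.267 h⁻¹. It drains into the target-making uptake with the pseudo-first-order coefficient u = 402 times substrate times catalyst, and into dormant form with D = 0.0448 h⁻¹. As charged, u was 0.362 h⁻¹, and the lag of the solution, 1.03 h, was short against the run of 5.0 d, so I let the level follow f = T/(T + u + D). I call f, the share of saturation at which transfer in equals both drains, the way back from dormant form not counted, the fill fraction; as charged it stood at 39.6 %.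

Putting f into the loss of substrate and integrating, I had substrate at half after 2.57 d and at a quarter after 4.55 d, before the reading. So I expected dissolved gas at 5.0 d a little above 66.4 % of saturation. With the equilibrium share 39.2 %, I expected target near 29.4 %. Leave the stirrer alone: T is the numerator of f.

The forecast gave 35 % and 72 %, its target above mine: “Dissolved gas sits near a quasi-steady level set by gas transfer against catalytic uptake”.

The flask gave 35.0 % and 71.7 %. By 0.500 d transfer had brought dissolved gas to 0.00833 M while substrate stood at 90.2 %; by 5.00 d uptake had taken substrate to 21 %, with isomer of the product at 44.1 % and dormant form at 0.0425 M. For the substrate left in this flask at 5.00 d, f came to 68.8 %. The neighbour flask read at 50 h held 59 % substrate, which gives f = 50.8 %, and its dissolved gas stood at 51.3 % of saturation.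

The numbers are made up; the run is a simulation.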